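**Retrosynthetic overview**

1. The strategy rests on ring A (C4a, C5, C6, C7, C8, C8a): it is a phloroglucinol ring fused through C4a–C8a to the 4-pyranone ring C, so C8–C7(O)–C6–C5(O) can be read as a β-keto ester chain hanging from C8a. Ring A is therefore opened at C4a–C5 (Claisen), which leads back to a 2-aryl-4-pyranone whose lateral carbon (the future C8) carries the side chain and a CO–CH2–CO2Me arm.
2. The β-keto ester arm comes from Masamune homologation of a lateral carboxylic acid, which comes from lateral lithiation/carboxylation. The C8–C1'' bond comes from lateral alkylation of 2-aryl-6-methyl-4-pyranone with a homochiral primary iodide.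
3. The iodide comes from (4R)-limonene 1,2-oxide: glycol cleavage, oxidation, methylenation, then decarboxylative iodination. This excises the former ring carbon C2, so that CH2I sits directly on the stereocentre.
4. Ring order: ring B is bought (benzoate), ring C is made in step 2, ring A in step 10; the 4'-O-MOM group is removed last.

Key step: step 10

**Remarks on the chemistry (assumptions)**
- (4R)-Limonene 1,2-oxide is the commercial cis/trans epoxide of (R)-(+)-limonene; (E)-4-methoxypent-3-en-2-one is the commercial methyl enol ether of acetylacetone. Both are taken as purchased.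
- The ring-C pyranone is made from this enol ether and not by acid cyclodehydration of a triketone, because strong acid would cleave the MOM ether.
- Compounds 14, 16, 17 and 18 are carried as mixtures of epimers at the future C8 (and of keto/enol tautomers), since this carbon becomes aromatic in step 10.

**Route**

Step 1
Reactants: 1 methyl 4-hydroxybenzoate
Product: 2 methyl 4-(methoxymethoxy)benzoate
Conditions: MOMCl, i-Pr2NEt, CH2Cl2, 0 °C → rt
Reagents that add atoms: chloromethyl methyl ether, COCCl
Why: O-alkylation of the phenol (MOM protection) should give an ether that survives every basic step of the route and can be removed at the end under mild acid.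

Step 2
Reactants: 2 methyl 4-(methoxymethoxy)benzoate; 3 (E)-4-methoxypent-3-en-2-one
Product: 5 2-[4-(methoxymethoxy)phenyl]-6-methyl-4H-pyran-4-one, via enol-ether diketone 4 (not isolated)
Conditions: 3, LiN(SiMe3)2 (2.3 equiv), THF, −78 °C; then 2, −78 °C → rt; AcOH; then PPTS (cat.), PhMe, 60 °C
Reagents that add atoms: none
Why: Crossed Claisen C-acylation of the kinetic lithium enolate of the β-methoxy enone by the non-enolisable aryl ester should give diketone 4, whose enol oxygen closes ring C by 6-endo conjugate addition–elimination of methanol (γ-pyrone synthesis from β-diketone enol ethers) under acid weak enough to spare the MOM ether.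

Step 3
Reactants: 6 (4R)-limonene 1,2-oxide (cis/trans mixture)
Product: 8 (3R)-6-oxo-3-(prop-1-en-2-yl)heptanal, via trans-diol 7 (not isolated)
Conditions: H5IO6, THF/H2O, 0 °C → rt
Reagents that add atoms: water, O
Why: Acid-promoted hydrolysis of either epoxide isomer to the trans-diol followed by Malaprade glycol cleavage should open the ring between C1 and C2 while leaving the isopropenyl group and the C4 stereocentre, which is not α to a carbonyl, untouched.

Step 4
Reactants: 8 (3R)-6-oxo-3-(prop-1-en-2-yl)heptanal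
Product: 9 (3R)-6-oxo-3-(prop-1-en-2-yl)heptanoic acid
Conditions: NaClO2, NaH2PO4, 2-methylbut-2-ene, t-BuOH/H2O, 0 °C → rt
Reagents that add atoms: NaClO2 (sodium chlorite), [Na+].[O-]Cl=O
Why: Pinnick oxidation is selective for the aldehyde, and the alkene scavenger removes HOCl before it can attack the isopropenyl group.

Step 5
Reactants: 9 (3R)-6-oxo-3-(prop-1-en-2-yl)heptanoic acid
Product: 10 (3R)-6-methyl-3-(prop-1-en-2-yl)hept-6-enoic acid
Conditions: Ph3PCH3Br (2.5 equiv), KOt-Bu (3.5 equiv), THF, 0 °C → rt; then 1 M HCl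
Reagents that add atoms: methyltriphenylphosphonium bromide (as Ph3P=CH2), C[P+](c1ccccc1)(c1ccccc1)c1ccccc1.[Br-]
Why: Wittig methylenation of the methyl ketone on the potassium carboxylate should install the second 1,1-disubstituted alkene, and the stereocentre (β to the carboxylate, γ to the ketone) cannot epimerise.

Step 6
Reactants: 10 (3R)-6-methyl-3-(prop-1-en-2-yl)hept-6-enoic acid
Product: 12 (5S)-6-iodo-2-methyl-5-(prop-1-en-2-yl)hex-1-ene, via Barton ester 11 (not isolated)
Conditions: 1-hydroxypyridine-2(1H)-thione, DCC, DMAP (cat.), CH2Cl2, 0 °C → rt, dark; then CHI3, PhH, hν (W lamp), rt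
Reagents that add atoms: iodoform, IC(I)I; 1-hydroxypyridine-2(1H)-thione, ON1C=CC=CC1=S (its atoms stay only in intermediate 11)
Why: Barton decarboxylative iodination removes the former C2 of limonene as CO2, and iodine transfer from excess CHI3 to the primary radical should outrun both 5-exo/6-endo cyclisation onto the distal alkene and homoallyl rearrangement, the stereocentre itself never being a radical centre.

Step 7
Reactants: 5 2-[4-(methoxymethoxy)phenyl]-6-methyl-4H-pyran-4-one; 12 (5S)-6-iodo-2-methyl-5-(prop-1-en-2-yl)hex-1-ene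
Product: 13 2-[4-(methoxymethoxy)phenyl]-6-[(3R)-6-methyl-3-(prop-1-en-2-yl)hept-6-en-1-yl]-4H-pyran-4-one
Conditions: 5, LiN(i-Pr)2 (1.05 equiv), THF, −78 °C; then 12, DMPU, −78 → 0 °C
Reagents that add atoms: none
Why: Lateral (vinylogous) deprotonation of the 2-methyl-4-pyranone gives an extended enolate that should be alkylated at the exocyclic carbon by the primary iodide in an SN2 reaction, forming the C8–C1'' bond without touching the adjacent stereocentre.

Step 8
Reactants: 13 2-[4-(methoxymethoxy)phenyl]-6-[(3R)-6-methyl-3-(prop-1-en-2-yl)hept-6-en-1-yl]-4H-pyran-4-one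
Product: 14 (4R)-2-{6-[4-(methoxymethoxy)phenyl]-4-oxo-4H-pyran-2-yl}-7-methyl-4-(prop-1-en-2-yl)oct-7-enoic acid (C2 epimers)
Conditions: LiN(i-Pr)2 (1.1 equiv), THF, −78 °C; CO2 (g), −78 → 0 °C; cold 1 M HCl to pH 3
Reagents that add atoms: carbon dioxide, O=C=O
Why: A second lateral lithiation at the only remaining pyranone-activated CH2 and carboxylation of the anion with CO2 should give the acid; the new stereocentre (future C8) is formed without control and is erased later.

Step 9
Reactants: 14 (4R)-2-{6-[4-(methoxymethoxy)phenyl]-4-oxo-4H-pyran-2-yl}-7-methyl-4-(prop-1-en-2-yl)oct-7-enoic acid; 15 potassium methyl malonate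
Product: 18 methyl (6R)-4-{6-[4-(methoxymethoxy)phenyl]-4-oxo-4H-pyran-2-yl}-9-methyl-3-oxo-6-(prop-1-en-2-yl)dec-9-enoate (C4 epimers), via acyl imidazolide 16 (not isolated), via acylmalonic half-ester 17 (not isolated)
Conditions: CDI, THF, rt; then 15, MgCl2, Et3N, MeCN/THF, rt → 40 °C; cold 1 M HCl
Reagents that add atoms: 1,1'-carbonyldiimidazole, O=C(n1ccnc1)n1ccnc1 (its imidazolyl group stays only in intermediate 16)
Why: Masamune–Brooks homologation, in which the acyl imidazolide C-acylates the neutral magnesium malonate and the adduct decarboxylates, should give the β-keto ester under near-neutral conditions that tolerate the acidic C–H next to the pyranone.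

Step 10
Reactants: 18 methyl (6R)-4-{6-[4-(methoxymethoxy)phenyl]-4-oxo-4H-pyran-2-yl}-9-methyl-3-oxo-6-(prop-1-en-2-yl)dec-9-enoate
Product: 19 5,7-dihydroxy-2-[4-(methoxymethoxy)phenyl]-8-[(2R)-5-methyl-2-(prop-1-en-2-yl)hex-5-en-1-yl]-4H-chromen-4-one
Conditions: Mg(OMe)2 (5 equiv), MeOH, 65 °C; then AcOH, 0 °C
Reagents that add atoms: none
Why: Proposed new method: Mg(OMe)2 turns 18 into magnesium enolates; C6–H is removed first, but proton exchange in MeOH should give the C8-deprotonated tautomer (or the C6,C8-dianion), whose charge runs from O7 over C8 and C8a to C4a and O4 and in which Mg2+ bridges O7 and the C5 ester carbonyl, so that C4a adds to C5, methoxide leaves and the C4a–H triketone enolises to the aromatic 5,7-diol, which makes the closure irreversible. The closest known reactions are Mg(OMe)2-mediated Claisen cyclisations of pyrone-masked tetraketides to acylphloroglucinols and base-mediated Claisen (Dieckmann-type) cyclisations of 3,5,7-triketo esters; new here is that the nucleophile is the α-carbon (C4a) of the vinylogous enolate of a 4-pyranone, which normally reacts at its γ-carbon. Ring A closes in a 6-(enolexo)-exo-trig mode. No stereocentre is formed: C8 becomes aromatic, so both epimers converge, and the side-chain stereocentre, which is not α to a carbonyl, is not touched. The step needs C-acylation at C4a to win over retro-Claisen cleavage at C7 and over methoxide opening of ring C; the tether lets only C4a (six atoms from C5) reach the ester, whereas C6 could reach C4 only through a bridged ring, and chelation keeps the β-keto ester as an enolate that resists cleavage.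

Step 11
Reactants: 19 5,7-dihydroxy-2-[4-(methoxymethoxy)phenyl]-8-[(2R)-5-methyl-2-(prop-1-en-2-yl)hex-5-en-1-yl]-4H-chromen-4-one
Product: 20 5,7-dihydroxy-2-(4-hydroxyphenyl)-8-[(2R)-5-methyl-2-(prop-1-en-2-yl)hex-5-en-1-yl]-4H-chromen-4-one (CNP0187326.1)
Conditions: HCl (1 M in MeOH), THF/MeOH, rt
Reagents that add atoms: none
Why: Acid-catalysed acetal exchange of the aryl MOM ether with methanol should free the 4'-phenol under conditions mild enough to leave the two 1,1-disubstituted alkenes unhydrated and uncyclised.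

**Compound list**

1 | methyl 4-hydroxybenzoate | COC(=O)c1ccc(O)cc1 | starting material
2 | methyl 4-(methoxymethoxy)benzoate | COCOc1ccc(cc1)C(=O)OC | intermediate
3 | (E)-4-methoxypent-3-en-2-one | CO/C(C)=C/C(C)=O | starting material
4 | 5-methoxy-1-[4-(methoxymethoxy)phenyl]hex-4-ene-1,3-dione | COCOc1ccc(cc1)C(=O)CC(=O)C=C(C)OC | intermediate (not isolated)
5 | 2-[4-(methoxymethoxy)phenyl]-6-methyl-4H-pyran-4-one | Cc1cc(=O)cc(-c2ccc(OCOC)cc2)o1 | intermediate
6 | (4R)-limonene 1,2-oxide, (4R)-1-methyl-4-(prop-1-en-2-yl)-7-oxabicyclo[4.1.0]heptane, cis/trans mixture | CC12OC1C[C@@H](CC2)C(C)=C | starting material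
7 | (1S,2S,4R)-1-methyl-4-(prop-1-en-2-yl)cyclohexane-1,2-diol | C[C@]1(O)CC[C@H](C[C@@H]1O)C(C)=C | intermediate (not isolated)
8 | (3R)-6-oxo-3-(prop-1-en-2-yl)heptanal | CC(=O)CC[C@H](CC=O)C(C)=C | intermediate
9 | (3R)-6-oxo-3-(prop-1-en-2-yl)heptanoic acid | CC(=O)CC[C@H](CC(=O)O)C(C)=C | intermediate
10 | (3R)-6-methyl-3-(prop-1-en-2-yl)hept-6-enoic acid | C=C(C)CC[C@H](CC(=O)O)C(C)=C | intermediate
11 | 2-thioxopyridin-1(2H)-yl (3R)-6-methyl-3-(prop-1-en-2-yl)hept-6-enoate | C=C(C)CC[C@H](CC(=O)ON1C=CC=CC1=S)C(C)=C | intermediate (not isolated)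
12 | (5S)-6-iodo-2-methyl-5-(prop-1-en-2-yl)hex-1-ene | C=C(C)CC[C@H](CI)C(C)=C | intermediate
13 | 2-[4-(methoxymethoxy)phenyl]-6-[(3R)-6-methyl-3-(prop-1-en-2-yl)hept-6-en-1-yl]-4H-pyran-4-one | C=C(C)CC[C@H](CCc1cc(=O)cc(-c2ccc(OCOC)cc2)o1)C(C)=C | intermediate
14 | (4R)-2-{6-[4-(methoxymethoxy)phenyl]-4-oxo-4H-pyran-2-yl}-7-methyl-4-(prop-1-en-2-yl)oct-7-enoic acid, C2 epimers | C=C(C)CC[C@H](CC(C(=O)O)c1cc(=O)cc(-c2ccc(OCOC)cc2)o1)C(C)=C | intermediate
15 | potassium methyl malonate | COC(=O)CC(=O)[O-].[K+] | starting material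
16 | 1-[(4R)-2-{6-[4-(methoxymethoxy)phenyl]-4-oxo-4H-pyran-2-yl}-7-methyl-4-(prop-1-en-2-yl)oct-7-enoyl]-1H-imidazole | C=C(C)CC[C@H](CC(C(=O)n1ccnc1)c1cc(=O)cc(-c2ccc(OCOC)cc2)o1)C(C)=C | intermediate (not isolated)
17 | 3-methoxy-3-oxo-2-[(4R)-2-{6-[4-(methoxymethoxy)phenyl]-4-oxo-4H-pyran-2-yl}-7-methyl-4-(prop-1-en-2-yl)oct-7-enoyl]propanoic acid | C=C(C)CC[C@H](CC(C(=O)C(C(=O)O)C(=O)OC)c1cc(=O)cc(-c2ccc(OCOC)cc2)o1)C(C)=C | intermediate (not isolated)
18 | methyl (6R)-4-{6-[4-(methoxymethoxy)phenyl]-4-oxo-4H-pyran-2-yl}-9-methyl-3-oxo-6-(prop-1-en-2-yl)dec-9-enoate, C4 epimers | C=C(C)CC[C@H](CC(C(=O)CC(=O)OC)c1cc(=O)cc(-c2ccc(OCOC)cc2)o1)C(C)=C | intermediate (key-step precursor)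
19 | 5,7-dihydroxy-2-[4-(methoxymethoxy)phenyl]-8-[(2R)-5-methyl-2-(prop-1-en-2-yl)hex-5-en-1-yl]-4H-chromen-4-one | C=C(C)CC[C@H](Cc1c(O)cc(O)c2c(=O)cc(-c3ccc(OCOC)cc3)oc12)C(C)=C | intermediate (key-step product)
20 | 5,7-dihydroxy-2-(4-hydroxyphenyl)-8-[(2R)-5-methyl-2-(prop-1-en-2-yl)hex-5-en-1-yl]-4H-chromen-4-one | C=C(C)CC[C@H](Cc1c(O)cc(O)c2c(=O)cc(-c3ccc(O)cc3)oc12)C(=C)C | target

**Step count**

Total: 11 steps. Longest linear sequence: 9 steps (6 → 8 → 9 → 10 → 12 → 13 → 14 → 18 → 19 → 20; steps 3 to 11).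

**Steps most likely to fail**

1. Step 10 (new method). The ring closure may not start because enolisation at C6 turns the ester into an unreactive enolate. The malonyl unit may also be lost by retro-Claisen cleavage at C7, or ring C may be opened by methoxide. The fallback makes the C8–C1'' bond by known sp3–sp2 cross-coupling on an intact flavone; it sets out from iodide 12 and comes back to the route at target 20. Zinc insertion into 12 (Zn dust, LiCl, THF) should give [(2S)-5-methyl-2-(prop-1-en-2-yl)hex-5-en-1-yl]zinc iodide F1. Commercial apigenin would be converted with MOMCl and NaH in DMF into 5,7-bis(methoxymethoxy)-2-[4-(methoxymethoxy)phenyl]-4H-chromen-4-one F2. Electrophilic iodination of this 5,7-dialkoxyflavone (BnMe3N·ICl2, CaCO3, CH2Cl2/MeOH) should go to C8 and give 8-iodo-5,7-bis(methoxymethoxy)-2-[4-(methoxymethoxy)phenyl]-4H-chromen-4-one F3. Negishi coupling of F1 with F3 (Pd(OAc)2, SPhos, THF) should give 5,7-bis(methoxymethoxy)-2-[4-(methoxymethoxy)phenyl]-8-[(2R)-5-methyl-2-(prop-1-en-2-yl)hex-5-en-1-yl]-4H-chromen-4-one F4, and HCl in MeOH would remove the three MOM groups to give 20.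

2. Step 7. The β-branched iodide may undergo E2 elimination to a conjugated diene, or the lateral anion may add to a second pyranone faster than it is alkylated. The fallback attaches the chain to the more nucleophilic dianion of acetylacetone before ring C exists; it sets out from iodide 12 (with ester 2) and comes back at 13. Commercial acetylacetone, deprotonated twice with LiN(i-Pr)2 in THF, should be alkylated by 12 at the terminal carbon to give (7R)-10-methyl-7-(prop-1-en-2-yl)undec-10-ene-2,4-dione F5. The dianion of F5, formed at the methyl terminus, would be acylated by 2 to give (8R)-1-[4-(methoxymethoxy)phenyl]-11-methyl-8-(prop-1-en-2-yl)dodec-11-ene-1,3,5-trione F6. Neutral cyclodehydration of F6 with Ph3P and CCl4 in THF, which spares both the MOM ether and the alkenes, should close ring C and give 13.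

3. Step 6. The primary radical may cyclise onto the distal alkene or undergo vinyl migration before iodine transfer, or chain-carrying radicals may add to the alkenes. The fallback removes the carbon by two-electron chemistry; it sets out from acid 10 and comes back at iodide 12. The dianion of 10 (LiN(i-Pr)2, 2.2 equiv, THF/DMPU) would be hydroxylated with O2 (then Na2SO3) to (3S)-2-hydroxy-6-methyl-3-(prop-1-en-2-yl)hept-6-enoic acid F7. Oxidative decarboxylation with Pb(OAc)4 in PhH should give (2S)-5-methyl-2-(prop-1-en-2-yl)hex-5-enal F8, which would be reduced at once with NaBH4 in MeOH at 0 °C, before the α-stereocentre can enolise, to (2S)-5-methyl-2-(prop-1-en-2-yl)hex-5-en-1-ol F9. Appel-type iodination (I2, PPh3, imidazole, CH2Cl2) would then give 12.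

**Further compounds**

F1 | step 10 | [(2S)-5-methyl-2-(prop-1-en-2-yl)hex-5-en-1-yl]zinc iodide | C=C(C)CC[C@H](C[Zn]I)C(C)=C
F2 | step 10 | 5,7-bis(methoxymethoxy)-2-[4-(methoxymethoxy)phenyl]-4H-chromen-4-one | COCOc1ccc(cc1)-c1cc(=O)c2c(OCOC)cc(OCOC)cc2o1
F3 | step 10 | 8-iodo-5,7-bis(methoxymethoxy)-2-[4-(methoxymethoxy)phenyl]-4H-chromen-4-one | COCOc1ccc(cc1)-c1cc(=O)c2c(OCOC)cc(OCOC)c(I)c2o1
F4 | step 10 | 5,7-bis(methoxymethoxy)-2-[4-(methoxymethoxy)phenyl]-8-[(2R)-5-methyl-2-(prop-1-en-2-yl)hex-5-en-1-yl]-4H-chromen-4-one | C=C(C)CC[C@H](Cc1c(OCOC)cc(OCOC)c2c(=O)cc(-c3ccc(OCOC)cc3)oc12)C(C)=C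
F5 | step 7 | (7R)-10-methyl-7-(prop-1-en-2-yl)undec-10-ene-2,4-dione | C=C(C)CC[C@H](CCC(=O)CC(C)=O)C(C)=C
F6 | step 7 | (8R)-1-[4-(methoxymethoxy)phenyl]-11-methyl-8-(prop-1-en-2-yl)dodec-11-ene-1,3,5-trione | C=C(C)CC[C@H](CCC(=O)CC(=O)CC(=O)c1ccc(OCOC)cc1)C(C)=C
F7 | step 6 | (3S)-2-hydroxy-6-methyl-3-(prop-1-en-2-yl)hept-6-enoic acid, C2 epimers | C=C(C)CC[C@H](C(O)C(=O)O)C(C)=C
F8 | step 6 | (2S)-5-methyl-2-(prop-1-en-2-yl)hex-5-enal | C=C(C)CC[C@H](C=O)C(C)=C
F9 | step 6 | (2S)-5-methyl-2-(prop-1-en-2-yl)hex-5-en-1-ol | C=C(C)CC[C@H](CO)C(C)=C
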